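How much J is left in the north-east flask at its last hour, with more L than before? Ask first where a flask must stop, then whether this one gets there.

| flask | J | L | G | time |
|---|---|---|---|---|
| west | 100 mM | 300 mM | 10.0 mM |  |
| south-east | 300 mM | 300 mM | 10.0 mM |  |
| north-east | 200 mM | 900 mM | 10.0 mM | 140 h |

* order of the initial rate in [J], near the charge of the west run, the rate being that where two percent of its J are E (one fixed amount of E, the same in the runs compared)
* J in the north-east run at 140 h, as a share of the J charged

- Overall: J + L -> E, with G as catalyst.
- Constant volume, constant temperature.
- An order is taken over about fifteen percent of the charge, up and down.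

| west run: time / h | west run: [J] / mM | south-east run: time / h | south-east run: [J] / mM |
|---|---|---|---|
| 5.6 | 80.4 | 5.6 | 272.9 |
| 9.6 | 71.9 | 9.6 | 261.6 |
| 16 | 61.2 | 16 | 248.2 |
| 28 | 49.0 | 28 | 235.1 |
| 48 | 35.6 | 48 | 221.9 |
| 82 | 26.1 | 82 | 213.2 |
| 140 | 19.4 | 140 | 208.0 |

(standard deviation of a reading: 0.5 mM)

Start with the last rows. The south-east run has lost 92.0 mM of J and has nearly stopped, yet 208.0 mM of J remains. Even counted wholly as E, that loss takes less L than was charged, so if L is what ends the run, L must be going elsewhere. From here I count J lost as if it were E, a rough count that ignores any J still held on the 10.0 mM of G. My guess is a waste growing with L squared, while E, with J plentiful, grows with L alone (pseudo-first-order in L).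

The south-east falls over its last two intervals then give a tail constant a, read as 0.0228 /h. Extending that tail puts the end of this run at 93.9 mM of J lost.

Now let c be the break-even level, the level of L at which E and waste take L equally. Each bit of L lost gives E the share c/(c+L). Summed from the charge L0 down to nothing, this gives a ceiling on E of c ln(1+L0/c). Fitting the south-east end by trial gives c = 46.9 mM.

For the north-east charge the ceiling is 141 mM, which would leave 29.5% of J. But J thins there, as in the west run, which has the same ceiling as the south-east run and reached 85.8% of it. Taking that fraction, I expect 39.5% of J.

The forecast differs: 52% of J, expecting a stall “whatever L does”, and an order of 0.48.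

The flask gives 42.1% of J and an order of 0.50, so the north-east run lost 116 mM of J, 82.1% of the ceiling as I counted it, in J lost.

    G + J → Dz + Q (17.89 /M/h)
    Dz + L → E + G (4.752 /M/h)
    G + Qa → Ja
    2 L → Ek (0.2477 /M/h)

The end is set by the waste of L together with the G that Qa takes, which leaves 5.09 mM of G working. Without Qa, c grows with the working G to 92.2 mM, and the ceiling rises to 219 mM. The same 82.1% then leaves 10.1% of J, and that simulated run holds 11.7%.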